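## Structural features

Glycyrrhizaisoflavone B, compound 30, is an achiral isoflavone: a 4H-chromen-4-one whose benzo ring (ring A, C4a to C8a) carries a methoxy group at C5 and a hydroxyl at C7, and whose pyranone ring (ring C) carries the aryl ring B at C3. Ring B is the benzo ring of a 2,2-dimethyl-2H-chromene; it is bonded to C3 through chromene C6 and has a free hydroxyl at chromene C8, ortho to the oxygen of the dimethylpyran ring (ring D), so ring B is a catechol with one oxygen locked in a cyclic tertiary allylic ether. The target has no stereocentre; the only stereocentre met on the way is a racemic carbinol carbon between rings A and B, which has no stereogenic neighbour and is finally oxidised to the C4 carbonyl. The fragile points are the styrene-type C3=C4 double bond and the tertiary allylic aryl ether of ring D (no hydrogenolysis, no strong Lewis acid, no electrophilic oxidant), the two phenols, and the C5 methoxy group peri to the carbonyl, which is the ether most easily lost to chelating Lewis acids. The real difficulty lies in ring A: the oxygens at C5, C7 and C8a are three different functions (methyl ether, free phenol, ring oxygen) placed around the acyl-bearing carbon C4a, and a phloroglucinol-based construction would have to tell three like oxygens apart. The key step exploits exactly this pattern: C4a stands between C5–OMe and C8a–O with C7–OH para to it, which is what a 2-substituted 3-methoxycyclobutenone (C4a, C5, C6), its ketene carbonyl (C7) and a siloxyalkyne (C8, C8a) deliver, each oxygen from a different source.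

## Logic of the disconnections

30 to 29: the two O–CH2OCH3 bonds (C7 oxygen, ring-B oxygen) are restored. One acetal type on both phenols allows a single final step and lets both oxygens pass through base, fluoride, organolithium, heat and oxidant. The skeleton is not simplified, but phenol chemistry is switched off in all earlier steps. The forward step must use acid mild enough to spare ring D and the C5 methyl ether.

29 to 27 by way of 28: O1–C2 and C2=C3 are cut; C2 is a one-carbon unit from a formamide acetal. This is the most dependable, metal-free closure of ring C. Ring C disappears and a benzyl aryl ketone linking rings A and B remains. The forward step needs the C8a hydroxyl free, every other phenol capped and an enolisable CH2.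

27 to 26 to 25 to 24 to 23: no skeletal bond is cut. In this order the O–Si bond at C8a is restored, the C4 carbonyl goes back to a carbinol, the carbinol is re-silylated and the acetal at the C7 oxygen is removed. C4 cannot be a ketone while ring A is made, because an acyl-substituted ketene is a heterodiene that the alkyne would trap in a [4+2] sense to give a pyranone, so C4 is carried as a silyl-protected carbinol. The gain is that 23 is exactly what the ring-forming step delivers. The demand is three protecting groups that leave under three regimes (buffered hydrogen fluoride for the alkyl silyl ether, fluoride anion for the aryl silyl ether, protic acid for the acetals). Because the carbinol is benzylic to a trioxygenated ring, the para oxygen is capped first in 24 and the freed carbinol 25 is oxidised without delay.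

23 to 15 and 19: C7–C8, C4a–C8a and C6–C7 are cut. Here ring A is built with its three oxygens already different, and no oxygen has to be differentiated afterwards. Ring A is reduced to a four-membered ring and a two-carbon alkyne. Both partners must survive 80–110 °C, and the regiochemistry rests on the polarisation of 19.

19 to 16: the O–Si and C–O bonds at the alkyne are cut. 19 is not treated as a catalogue compound, and this cut leads back to 16. The forward step needs oxygen transfer to the metalated alkyne at low temperature and silylation on oxygen, which the bulky silyl group favours.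

15 to 14 to 11 and 12 by way of 13: two C–H bonds at C4 of the cyclobutenone go back to C–Cl, then C1–C2 and C3–C4 of the four-membered ring are cut. A ketene–ynol ether cycloaddition is the direct entry to a 3-alkoxycyclobutenone with the side chain at C2. The ring is traded for an acyclic ynol ether. The ynol ether must react faster than the chromene alkene, and the dechlorination is run in methanol so that any alkoxy exchange at the vinylogous ester is degenerate.

11 to 7 and 8 by way of 9 and 10: the C–C bond between the carbinol carbon and the alkyne, and the O–Si bond, are cut. The molecule splits into an arylacetaldehyde and a two-carbon acetal whose methoxy group ends as the C5 methoxy of 30. Addition must outrun enolisation of the aldehyde, and the alkoxide is silylated in the flask because the free alkoxyethynyl carbinol rearranges with traces of acid.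

7 to 6 to 5: the carbon–carbon bond made by the one-carbon homologation is cut. The ring-B fragment is best prepared as an aryl aldehyde, because the formyl group controls the first step. The hydrolysis of 6 must spare the aryl acetal.

5 to 4 to 3 to 1 and 2: the aryl C–C bond to chromene C4 is cut (with reopening of ring D), then the O–CH2OCH3 bond and the aryl O–C(CH3)2 bond. This leads to 1 and 2, both catalogue compounds. The forward steps rely on the higher acidity of the hydroxyl para to the formyl group, and on the blocked C3 oxygen that leaves only one ortho position for the rearrangement.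

## Other disconnections considered

Alternative 1: Ring A would be disconnected at C4a–C5 and C8–C8a. In the forward direction the ketene-acetal diene 1,1-dimethoxy-3-(trimethylsilyloxy)buta-1,3-diene A3 would add across C5=C6 of the sulfinyl-activated pyranone 3-[8-(methoxymethoxy)-2,2-dimethyl-2H-chromen-6-yl]-5-(phenylsulfinyl)-4H-pyran-4-one A2. Elimination of the sulfinyl group and of one methoxy group from the adduct, with loss of the silyl group, would give 7-hydroxy-5-methoxy-3-[8-(methoxymethoxy)-2,2-dimethyl-2H-chromen-6-yl]-4H-chromen-4-one A1.
- In its favour: rings B, C and D are in place before ring A is made, and A3 itself supplies the methoxy (ketene acetal carbon) and the free hydroxyl (silyl enol ether carbon). A1 is one deprotection from 30, which is clearly better than the six steps the chosen plan needs after its key step.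
- Against it: A2 is an unsymmetrical 3,5-disubstituted pyran-4-one that needs a multi-step synthesis of its own. A pyran-4-one is a vinylogous ester with aromatic character and should be a reluctant dienophile, so the sulfinyl group must act as both activator and leaving group. A3 is sensitive to hydrolysis.
- Comparison: on structure the two plans are equal, since both create ring A de novo with the oxygens already different. On mechanism both are polarity-controlled pericyclic reactions, but the cyclobutenone–siloxyalkyne union rests on a better-defined reaction class than cycloaddition to a pyranone. On step economy Alternative 1 would be the equal or the better only if A2 could be reached in about six steps, which is uncertain.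

Alternative 2: The chromene alkene C3''=C4'' of ring D would be disconnected. In the forward direction the second-generation Grubbs catalyst RuCl2(=CHPh)(PCy3)(H2IMes) would join the aryl vinyl group and the 1,1-dimethylallyl ether of 3-ethenyl-5-(methoxymethoxy)-4-[(2-methylbut-3-en-2-yl)oxy]benzaldehyde A5, with expulsion of the two terminal methylene carbons. The product would be 8-(methoxymethoxy)-2,2-dimethyl-2H-chromene-6-carbaldehyde A4. A4 is the same compound as 5.
- In its favour: the ring would close near 40 °C under neutral conditions, against roughly 190 °C for the rearrangement of 4. On mildness it is the better method.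
- Against it: A5 needs an extra halogenation and vinylation at C5 and a hindered tertiary allyl aryl ether flanked by two ortho substituents, which is hard to make and prone to ionise or rearrange. This is several steps where the chosen plan needs one to reach A4, and it consumes the costly catalyst RuCl2(=CHPh)(PCy3)(H2IMes).
- Comparison: on structure the outcome is the same, since A4 and 5 are one compound. This cut addresses only ring D and leaves ring A untouched, so it would have to be combined with one of the other strategies. On mechanism a catalytic metathesis stands against a reagent-free thermal pericyclic cascade; the metathesis is milder, the cascade needs no metal. On step economy it is worse.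

Alternative 3: Ring C would be disconnected at O1–C8a and C4–C4a. In the forward direction CsF would release 3-methoxy-5-(methoxymethoxy)benzyne A9 from the silyl triflate 3-methoxy-5-(methoxymethoxy)-2-(trimethylsilyl)phenyl trifluoromethanesulfonate A7. The enolate oxygen of methyl 3-hydroxy-2-[8-(methoxymethoxy)-2,2-dimethyl-2H-chromen-6-yl]prop-2-enoate A8 would add to the carbon of A9 remote from the methoxy group, and the aryl anion next to the methoxy group would attack the ester. The product would be 5-methoxy-7-(methoxymethoxy)-3-[8-(methoxymethoxy)-2,2-dimethyl-2H-chromen-6-yl]-4H-chromen-4-one A6. A6 is the same compound as 29.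
- In its favour: it is the most convergent of all the plans. Ring A comes from a resorcinol derivative, A8 is about three operations from 7, and A6 is one step from 30. The whole synthesis would be several steps shorter than the chosen one, so on step economy and convergence it is the better plan. The sense of nucleophilic addition to a 3-alkoxyaryne such as A9 is well understood and matches the target, so on regiochemical rationale it is the equal.
- Against it: the enolate of A8 is ambident, and C-arylation followed by acyl transfer could compete with O-arylation. Protonation of the aryl anion before ring closure would stop at an open aryl vinyl ether. A7 needs a four- to five-step preparation. The differentiation of the ring-A oxygens is moved into the synthesis of A7 and not solved by the key step.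
- Comparison: on structure both plans reach the same protected isoflavone, A6 being 29, but only the chosen plan sets the oxygen pattern of ring A in the ring-forming step itself. On mechanism the chosen plan rests on a cascade whose regiochemistry is fixed by connectivity, whereas the annulation of A9 depends on O- versus C-selectivity of an ambident enolate. Alternative 3 would win overall if that O-selective annulation were reliable on A8.

Key step: step 10

Remark on the chemistry: following the mechanism, the ketene carbonyl carbon becomes C7, the alkyne CH becomes C8, the silyloxy-bearing alkyne carbon becomes C8a, and cyclobutenone C2, C3 and C4 become C4a, C5 and C6. The structures of 15, 19 and 23 agree with this mapping.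
Remark on the chemistry: 19 is assumed not to be a catalogue compound and is prepared in step 9. The carbinol carbon is racemic throughout and is removed by oxidation, so no stereocontrol is required.

## Route

Step 1
Reactants: 1 3,4-dihydroxybenzaldehyde; 2 3-chloro-3-methylbut-1-yne
Product: 3 3-hydroxy-4-[(2-methylbut-3-yn-2-yl)oxy]benzaldehyde
Conditions: K2CO3, KI, CuI (cat.), acetone, 56 °C, argon
Reagents that add atoms: none
Why: The hydroxyl para to the formyl group is the more acidic one, so with about one equivalent of carbonate the 4-phenoxide is the nucleophile; CuI-assisted Williamson-type etherification of the tertiary propargylic chloride gives the aryl 1,1-dimethylpropargyl ether.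

Step 2
Reactants: 3 3-hydroxy-4-[(2-methylbut-3-yn-2-yl)oxy]benzaldehyde
Product: 4 3-(methoxymethoxy)-4-[(2-methylbut-3-yn-2-yl)oxy]benzaldehyde
Conditions: MOMCl, i-Pr2NEt, CH2Cl2, 0 °C → rt
Reagents that add atoms: chloromethyl methyl ether, COCCl
Why: Standard MOM protection of the remaining phenol with an amine base; the acetal blocks the C3 oxygen so that the rearrangement of step 3 can only go to C5, and it tolerates all later basic, organometallic, thermal and fluoride steps.

Step 3
Reactants: 4 3-(methoxymethoxy)-4-[(2-methylbut-3-yn-2-yl)oxy]benzaldehyde
Product: 5 8-(methoxymethoxy)-2,2-dimethyl-2H-chromene-6-carbaldehyde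
Conditions: N,N-diethylaniline, 190 °C
Reagents that add atoms: none
Why: Aromatic propargyl Claisen rearrangement: a [3,3] shift to the only free ortho position, tautomerisation to the allenyl phenol, a 1,5-hydrogen shift and an oxa-six-electron electrocyclization give the 2,2-dimethyl-2H-chromene; the basic solvent protects the MOM acetal.

Step 4
Reactants: 5 8-(methoxymethoxy)-2,2-dimethyl-2H-chromene-6-carbaldehyde
Product: 6 6-(2-methoxyethenyl)-8-(methoxymethoxy)-2,2-dimethyl-2H-chromene (E/Z mixture)
Conditions: Ph3P(CH2OMe)Cl, KOt-Bu, THF, 0 °C → rt
Reagents that add atoms: (methoxymethyl)triphenylphosphonium chloride, COC[P+](c1ccccc1)(c1ccccc1)c1ccccc1.[Cl-]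
Why: Wittig olefination with the methoxymethylene ylide; both geometric isomers of the enol ether lead to the same aldehyde, so the mixture is used as such.

Step 5
Reactants: 6 6-(2-methoxyethenyl)-8-(methoxymethoxy)-2,2-dimethyl-2H-chromene (E/Z mixture)
Product: 7 2-[8-(methoxymethoxy)-2,2-dimethyl-2H-chromen-6-yl]acetaldehyde
Conditions: 2 M aq. HCl, THF, rt; used without delay
Reagents that add atoms: water, O
Why: Acid-catalysed enol ether hydrolysis; carbon protonation of an enol ether is far faster than ionisation of a formaldehyde acetal, so dilute aqueous acid at room temperature should spare the aryl MOM ether and ring D.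

Step 6
Reactants: 7 2-[8-(methoxymethoxy)-2,2-dimethyl-2H-chromen-6-yl]acetaldehyde; 8 2-chloro-1,1-dimethoxyethane (chloroacetaldehyde dimethyl acetal)
Product: 11 triethyl({4-methoxy-1-[8-(methoxymethoxy)-2,2-dimethyl-2H-chromen-6-yl]but-3-yn-2-yl}oxy)silane (racemic), via lithium methoxyacetylide 9 (not isolated), via lithium alkoxide 10 (not isolated)
Conditions: Et2NH, n-BuLi, THF, 0 °C, then 8; then 7, −78 °C; then Et3SiCl, −78 → 0 °C
Reagents that add atoms: chlorotriethylsilane, CC[Si](Cl)(CC)CC
Why: Three equivalents of LiNEt2 convert 8 into lithium methoxyacetylide 9 by double elimination and deprotonation, and 9 adds to the aldehyde (acetylide 1,2-addition; the new carbinol centre is racemic and needs no control). The alkoxide 10 is silylated in the flask, so the acid-sensitive alkoxyethynyl carbinol, which is prone to Meyer–Schuster-type rearrangement to an unsaturated ester, is never isolated.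

Step 7
Reactants: 11 triethyl({4-methoxy-1-[8-(methoxymethoxy)-2,2-dimethyl-2H-chromen-6-yl]but-3-yn-2-yl}oxy)silane (racemic); 12 trichloroacetyl chloride
Product: 14 4,4-dichloro-3-methoxy-2-{2-[8-(methoxymethoxy)-2,2-dimethyl-2H-chromen-6-yl]-1-(triethylsilyloxy)ethyl}cyclobut-2-en-1-one (racemic), via dichloroketene 13 (not isolated)
Conditions: Zn–Cu couple, Et2O/DME, 0 °C → rt, slow addition of 12
Reagents that add atoms: none
Why: Ketene–alkyne [2+2] cycloaddition: the nucleophilic ynol ether carbon that bears the side chain bonds to the ketene carbonyl carbon, so the carbonyl ends next to the side chain and the CCl2 group next to the methoxy carbon. The ynol ether is far more nucleophilic than the chromene alkene, and DME ties up the ZnCl2 that is formed.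

Step 8
Reactants: 14 4,4-dichloro-3-methoxy-2-{2-[8-(methoxymethoxy)-2,2-dimethyl-2H-chromen-6-yl]-1-(triethylsilyloxy)ethyl}cyclobut-2-en-1-one (racemic)
Product: 15 3-methoxy-2-{2-[8-(methoxymethoxy)-2,2-dimethyl-2H-chromen-6-yl]-1-(triethylsilyloxy)ethyl}cyclobut-2-en-1-one (racemic)
Conditions: Zn, AcOH, TMEDA, MeOH, 0 °C
Reagents that add atoms: none
Why: Reductive dechlorination alpha to the carbonyl by zinc in amine-buffered acetic acid, which is mild enough for the silyl ether; methanol is the co-solvent so that any addition–elimination at the vinylogous ester carbon is degenerate.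

Step 9
Reactants: 16 acetylene
Product: 19 (triisopropylsilyloxy)ethyne, via lithium acetylide 17 (not isolated), via lithium ethynolate 18 (not isolated)
Conditions: n-BuLi, THF, −78 °C; LiOOt-Bu (from t-BuOOH and LiN(SiMe3)2), −78 → −10 °C; i-Pr3SiOTf, −78 °C
Reagents that add atoms: tert-butyl hydroperoxide, CC(C)(C)OO; triisopropylsilyl trifluoromethanesulfonate, CC(C)[Si](OS(=O)(=O)C(F)(F)F)(C(C)C)C(C)C
Why: Electrophilic oxygen transfer from lithium tert-butylperoxide to the lithium acetylide gives the ynolate 18, and the bulky silyl triflate silylates it on oxygen; this is the known acetylide-oxidation route to siloxyalkynes, applied here to acetylene itself.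

Step 10
Reactants: 15 3-methoxy-2-{2-[8-(methoxymethoxy)-2,2-dimethyl-2H-chromen-6-yl]-1-(triethylsilyloxy)ethyl}cyclobut-2-en-1-one (racemic); 19 (triisopropylsilyloxy)ethyne
Product: 23 3-methoxy-4-{2-[8-(methoxymethoxy)-2,2-dimethyl-2H-chromen-6-yl]-1-(triethylsilyloxy)ethyl}-5-(triisopropylsilyloxy)phenol (racemic), via vinylketene 20 (not isolated), via vinylcyclobutenone 21 (not isolated), via dienylketene 22 (not isolated)
Conditions: toluene, 80 → 110 °C, sealed tube, 19 (2 equiv)
Reagents that add atoms: none
Why: Thermal four-electron electrocyclic opening of 15 (only the C1–C4 bond can open) gives vinylketene 20, whose ketene carbon is attacked by the nucleophilic CH terminus of 19 in a regiospecific [2+2] cycloaddition that makes C7–C8 and C4a–C8a and gives 21. A second four-electron opening gives dienylketene 22, and a thermal six-electron electrocyclization makes C6–C7 and closes ring A as a cyclohexadienone that tautomerises to the phenol. The closest known reaction type is the Danheiser benzannulation of cyclobutenones with siloxyalkynes to resorcinol monosilyl ethers. Ring A is thus closed by a disrotatory six-electron electrocyclization of a dienylketene. No stereocentre is created that persists: the quaternary carbon of 21 is transient and the carbinol carbon stays racemic. The selectivity needed is regiochemical (side-chain carbon between the methoxy and silyloxy carbons, free hydroxyl para to it) and is secured by the polarisation of the siloxyalkyne together with the fixed connectivity of 15. Chemoselectivity over the chromene alkene follows from the much higher nucleophilicity of 19, and the excess of 19 limits acylation of the product phenol by 20.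

Step 11
Reactants: 23 3-methoxy-4-{2-[8-(methoxymethoxy)-2,2-dimethyl-2H-chromen-6-yl]-1-(triethylsilyloxy)ethyl}-5-(triisopropylsilyloxy)phenol (racemic)
Product: 24 6-{2-[2-methoxy-4-(methoxymethoxy)-6-(triisopropylsilyloxy)phenyl]-2-(triethylsilyloxy)ethyl}-8-(methoxymethoxy)-2,2-dimethyl-2H-chromene (racemic)
Conditions: MOMCl, i-Pr2NEt, CH2Cl2, 0 °C → rt
Reagents that add atoms: chloromethyl methyl ether, COCCl
Why: MOM protection of the unhindered C7 phenol with an amine base; capping the para oxygen shuts off quinone methide formation from the benzylic silyl ether and lets both acetals fall in one final step.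

Step 12
Reactants: 24 6-{2-[2-methoxy-4-(methoxymethoxy)-6-(triisopropylsilyloxy)phenyl]-2-(triethylsilyloxy)ethyl}-8-(methoxymethoxy)-2,2-dimethyl-2H-chromene (racemic)
Product: 25 1-[2-methoxy-4-(methoxymethoxy)-6-(triisopropylsilyloxy)phenyl]-2-[8-(methoxymethoxy)-2,2-dimethyl-2H-chromen-6-yl]ethan-1-ol (racemic)
Conditions: HF·pyridine, pyridine, THF, 0 °C; crude product taken on directly
Reagents that add atoms: none
Why: Under buffered acidic fluoride a secondary alkyl triethylsilyl ether is cleaved much faster than an aryl triisopropylsilyl ether (the order reverses only with basic fluoride); the pyridine buffer keeps the electron-rich benzylic carbinol from ionising.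

Step 13
Reactants: 25 1-[2-methoxy-4-(methoxymethoxy)-6-(triisopropylsilyloxy)phenyl]-2-[8-(methoxymethoxy)-2,2-dimethyl-2H-chromen-6-yl]ethan-1-ol (racemic)
Product: 26 1-[2-methoxy-4-(methoxymethoxy)-6-(triisopropylsilyloxy)phenyl]-2-[8-(methoxymethoxy)-2,2-dimethyl-2H-chromen-6-yl]ethan-1-one
Conditions: Dess–Martin periodinane, NaHCO3, CH2Cl2, 0 °C → rt
Reagents that add atoms: none
Why: Dess–Martin oxidation of the secondary benzylic alcohol under bicarbonate buffer; all phenols are capped and the chromene alkene is inert to the periodinane, and the stereocentre disappears here.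

Step 14
Reactants: 26 1-[2-methoxy-4-(methoxymethoxy)-6-(triisopropylsilyloxy)phenyl]-2-[8-(methoxymethoxy)-2,2-dimethyl-2H-chromen-6-yl]ethan-1-one
Product: 27 1-[2-hydroxy-6-methoxy-4-(methoxymethoxy)phenyl]-2-[8-(methoxymethoxy)-2,2-dimethyl-2H-chromen-6-yl]ethan-1-one
Conditions: n-Bu4NF, AcOH, THF, 0 °C
Reagents that add atoms: none
Why: Fluoride cleaves the aryl silyl ether readily because the phenoxide is stabilised by the ortho acyl group; acetic acid buffering avoids aldol chemistry of the deoxybenzoin, and the MOM acetals are untouched.

Step 15
Reactants: 27 1-[2-hydroxy-6-methoxy-4-(methoxymethoxy)phenyl]-2-[8-(methoxymethoxy)-2,2-dimethyl-2H-chromen-6-yl]ethan-1-one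
Product: 29 5-methoxy-7-(methoxymethoxy)-3-[8-(methoxymethoxy)-2,2-dimethyl-2H-chromen-6-yl]-4H-chromen-4-one, via enaminone 28 (not isolated)
Conditions: Me2NCH(OMe)2, THF, 65 °C
Reagents that add atoms: N,N-dimethylformamide dimethyl acetal, COC(OC)N(C)C
Why: Condensation of the active methylene with the formamide acetal gives enaminone 28; conjugate addition of the ortho phenol and loss of dimethylamine close ring C, which is the standard deoxybenzoin route to isoflavones.

Step 16
Reactants: 29 5-methoxy-7-(methoxymethoxy)-3-[8-(methoxymethoxy)-2,2-dimethyl-2H-chromen-6-yl]-4H-chromen-4-one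
Product: 30 glycyrrhizaisoflavone B, 7-hydroxy-3-(8-hydroxy-2,2-dimethyl-2H-chromen-6-yl)-5-methoxy-4H-chromen-4-one
Conditions: 3 M HCl, MeOH/THF, 40 °C
Reagents that add atoms: none
Why: Acid-catalysed acetal exchange with methanol removes both MOM groups; the aryl methyl ether and the 2,2-dimethylchromene should be stable to dilute methanolic acid at this temperature.

## Compound list

1 | 3,4-dihydroxybenzaldehyde | O=Cc1ccc(O)c(O)c1 | starting material
2 | 3-chloro-3-methylbut-1-yne | CC(C)(Cl)C#C | starting material
3 | 3-hydroxy-4-[(2-methylbut-3-yn-2-yl)oxy]benzaldehyde | O=Cc1ccc(OC(C)(C)C#C)c(O)c1 | intermediate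
4 | 3-(methoxymethoxy)-4-[(2-methylbut-3-yn-2-yl)oxy]benzaldehyde | O=Cc1ccc(OC(C)(C)C#C)c(OCOC)c1 | intermediate
5 | 8-(methoxymethoxy)-2,2-dimethyl-2H-chromene-6-carbaldehyde | O=Cc1cc(OCOC)c2OC(C)(C)C=Cc2c1 | intermediate
6 | 6-(2-methoxyethenyl)-8-(methoxymethoxy)-2,2-dimethyl-2H-chromene (E/Z mixture) | COC=Cc1cc(OCOC)c2OC(C)(C)C=Cc2c1 | intermediate
7 | 2-[8-(methoxymethoxy)-2,2-dimethyl-2H-chromen-6-yl]acetaldehyde | O=CCc1cc(OCOC)c2OC(C)(C)C=Cc2c1 | intermediate
8 | 2-chloro-1,1-dimethoxyethane (chloroacetaldehyde dimethyl acetal) | COC(CCl)OC | starting material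
9 | lithium methoxyacetylide (not isolated) | COC#C[Li] | intermediate
10 | lithium 4-methoxy-1-[8-(methoxymethoxy)-2,2-dimethyl-2H-chromen-6-yl]but-3-yn-2-olate (racemic, not isolated) | COC#CC(Cc1cc(OCOC)c2OC(C)(C)C=Cc2c1)O[Li] | intermediate
11 | triethyl({4-methoxy-1-[8-(methoxymethoxy)-2,2-dimethyl-2H-chromen-6-yl]but-3-yn-2-yl}oxy)silane (racemic) | COC#CC(Cc1cc(OCOC)c2OC(C)(C)C=Cc2c1)O[Si](CC)(CC)CC | intermediate
12 | trichloroacetyl chloride | O=C(Cl)C(Cl)(Cl)Cl | starting material
13 | dichloroketene (not isolated) | O=C=C(Cl)Cl | intermediate
14 | 4,4-dichloro-3-methoxy-2-{2-[8-(methoxymethoxy)-2,2-dimethyl-2H-chromen-6-yl]-1-(triethylsilyloxy)ethyl}cyclobut-2-en-1-one (racemic) | COC1=C(C(Cc2cc(OCOC)c3OC(C)(C)C=Cc3c2)O[Si](CC)(CC)CC)C(=O)C1(Cl)Cl | intermediate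
15 | 3-methoxy-2-{2-[8-(methoxymethoxy)-2,2-dimethyl-2H-chromen-6-yl]-1-(triethylsilyloxy)ethyl}cyclobut-2-en-1-one (racemic) | COC1=C(C(Cc2cc(OCOC)c3OC(C)(C)C=Cc3c2)O[Si](CC)(CC)CC)C(=O)C1 | intermediate
16 | acetylene | C#C | starting material
17 | lithium acetylide (not isolated) | C#C[Li] | intermediate
18 | lithium ethynolate (not isolated) | C#CO[Li] | intermediate
19 | (triisopropylsilyloxy)ethyne | C#CO[Si](C(C)C)(C(C)C)C(C)C | intermediate
20 | 3-methoxy-2-{2-[8-(methoxymethoxy)-2,2-dimethyl-2H-chromen-6-yl]-1-(triethylsilyloxy)ethyl}buta-1,3-dien-1-one (racemic, not isolated) | C=C(OC)C(=C=O)C(Cc1cc(OCOC)c2OC(C)(C)C=Cc2c1)O[Si](CC)(CC)CC | intermediate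
21 | 4-(1-methoxyethenyl)-4-{2-[8-(methoxymethoxy)-2,2-dimethyl-2H-chromen-6-yl]-1-(triethylsilyloxy)ethyl}-3-(triisopropylsilyloxy)cyclobut-2-en-1-one (mixture of diastereomers, not isolated) | O=C1C=C(O[Si](C(C)C)(C(C)C)C(C)C)C1(C(OC)=C)C(Cc1cc(OCOC)c2OC(C)(C)C=Cc2c1)O[Si](CC)(CC)CC | intermediate
22 | 5-methoxy-4-{2-[8-(methoxymethoxy)-2,2-dimethyl-2H-chromen-6-yl]-1-(triethylsilyloxy)ethyl}-3-(triisopropylsilyloxy)hexa-1,3,5-trien-1-one (racemic, not isolated) | O=C=CC(O[Si](C(C)C)(C(C)C)C(C)C)=C(C(OC)=C)C(Cc1cc(OCOC)c2OC(C)(C)C=Cc2c1)O[Si](CC)(CC)CC | intermediate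
23 | 3-methoxy-4-{2-[8-(methoxymethoxy)-2,2-dimethyl-2H-chromen-6-yl]-1-(triethylsilyloxy)ethyl}-5-(triisopropylsilyloxy)phenol (racemic) | COc1cc(O)cc(O[Si](C(C)C)(C(C)C)C(C)C)c1C(Cc1cc(OCOC)c2OC(C)(C)C=Cc2c1)O[Si](CC)(CC)CC | intermediate
24 | 6-{2-[2-methoxy-4-(methoxymethoxy)-6-(triisopropylsilyloxy)phenyl]-2-(triethylsilyloxy)ethyl}-8-(methoxymethoxy)-2,2-dimethyl-2H-chromene (racemic) | COc1cc(OCOC)cc(O[Si](C(C)C)(C(C)C)C(C)C)c1C(Cc1cc(OCOC)c2OC(C)(C)C=Cc2c1)O[Si](CC)(CC)CC | intermediate
25 | 1-[2-methoxy-4-(methoxymethoxy)-6-(triisopropylsilyloxy)phenyl]-2-[8-(methoxymethoxy)-2,2-dimethyl-2H-chromen-6-yl]ethan-1-ol (racemic) | COc1cc(OCOC)cc(O[Si](C(C)C)(C(C)C)C(C)C)c1C(O)Cc1cc(OCOC)c2OC(C)(C)C=Cc2c1 | intermediate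
26 | 1-[2-methoxy-4-(methoxymethoxy)-6-(triisopropylsilyloxy)phenyl]-2-[8-(methoxymethoxy)-2,2-dimethyl-2H-chromen-6-yl]ethan-1-one | COc1cc(OCOC)cc(O[Si](C(C)C)(C(C)C)C(C)C)c1C(=O)Cc1cc(OCOC)c2OC(C)(C)C=Cc2c1 | intermediate
27 | 1-[2-hydroxy-6-methoxy-4-(methoxymethoxy)phenyl]-2-[8-(methoxymethoxy)-2,2-dimethyl-2H-chromen-6-yl]ethan-1-one | COc1cc(OCOC)cc(O)c1C(=O)Cc1cc(OCOC)c2OC(C)(C)C=Cc2c1 | intermediate
28 | 3-(dimethylamino)-1-[2-hydroxy-6-methoxy-4-(methoxymethoxy)phenyl]-2-[8-(methoxymethoxy)-2,2-dimethyl-2H-chromen-6-yl]prop-2-en-1-one (not isolated) | COc1cc(OCOC)cc(O)c1C(=O)C(=CN(C)C)c1cc(OCOC)c2OC(C)(C)C=Cc2c1 | intermediate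
29 | 5-methoxy-7-(methoxymethoxy)-3-[8-(methoxymethoxy)-2,2-dimethyl-2H-chromen-6-yl]-4H-chromen-4-one | COc1cc(OCOC)cc2occ(-c3cc(OCOC)c4c(c3)C=CC(C)(C)O4)c(=O)c12 | intermediate
30 | glycyrrhizaisoflavone B, 7-hydroxy-3-(8-hydroxy-2,2-dimethyl-2H-chromen-6-yl)-5-methoxy-4H-chromen-4-one | COc1cc(O)cc2occ(-c3cc(O)c4c(c3)C=CC(C)(C)O4)c(=O)c12 | target

## Step count and least certain steps

Total: 16 steps. Longest linear sequence: 15 steps (steps 1 to 8 and 10 to 16); step 9 is a one-step side branch.

Step 10 (key step). The most likely failure is thermal loss of triethylsilanol from the product, because the new free hydroxyl stands para to a benzylic silyl ether on a ring with two further donors (quinone methide formation followed by tautomerisation). Further risks are acylation of the product phenol by the vinylketene and slow ring opening of the donor-stabilised cyclobutenone. The fallback sets out from 11 and comes back at 24, with the roles of the partners exchanged. Commercial cyclobutane-1,3-dione would be O-alkylated (MOMCl, i-Pr2NEt) to 3-(methoxymethoxy)cyclobut-2-en-1-one F1. Heating F1 with the ynol ether 11 (toluene, 80 °C then about 150 °C) is the alkoxyalkyne form of the same benzannulation and should give 3-methoxy-5-(methoxymethoxy)-2-{2-[8-(methoxymethoxy)-2,2-dimethyl-2H-chromen-6-yl]-1-(triethylsilyloxy)ethyl}phenol F2. Here the methoxy group comes from the alkyne, the C7 oxygen arrives already protected, and the new hydroxyl is the C8a oxygen, ortho and not para to the benzylic ether. Silylation of F2 (i-Pr3SiOTf, 2,6-lutidine) gives 24, so that steps 7 to 11 are not needed.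

Step 9. Disproportionation of monolithium acetylide to the dilithium compound during the warming needed for oxygen transfer, and loss of the volatile product, are the likely problems. The fallback sets out from 16 and comes back at 19. Acetylene would be monosilylated (n-BuLi, Me3SiCl) to ethynyltrimethylsilane F3, which is also a catalogue compound and whose lithium derivative is stable at 0 °C. The same peroxide oxidation and O-silylation of F3 would give trimethyl{[tri(propan-2-yl)silyloxy]ethynyl}silane F4. Brief treatment of F4 with K2CO3 in methanol at 0 °C would remove the carbon-bound silyl group, the bulk of the triisopropylsilyl group shielding the O–Si bond, and give 19.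

Step 6. Enolisation and self-condensation of the arylacetaldehyde by the basic species present (acetylide, LiOMe) may compete with addition, and incomplete silylation would expose the carbinol to rearrangement on work-up. The fallback sets out from 7 and comes back at 15 without any ynol ether. Cyclobutane-1,3-dione and methanol (TsOH cat.) give 3-methoxycyclobut-2-en-1-one F5, and iodine with pyridine converts F5 into 2-iodo-3-methoxycyclobut-2-en-1-one F6. A Nozaki–Hiyama–Kishi coupling of F6 with 7 (CrCl2, NiCl2 cat., DMF, rt), which is non-basic and aldehyde-selective, gives 2-{1-hydroxy-2-[8-(methoxymethoxy)-2,2-dimethyl-2H-chromen-6-yl]ethyl}-3-methoxycyclobut-2-en-1-one F7. Silylation of F7 (Et3SiCl, imidazole) gives 15; steps 7 and 8 are bypassed as well.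

Step 7. Competing cycloaddition of the electrophilic ketene to the chromene double bond, and desilylation or ionisation of the propargylic ether by ZnCl2, are the main risks. The fallback sets out from 11 and comes back at 15. The halogenated ketene and the reductive step are abandoned, and 11 is treated with ketene gas (from pyrolysis of acetone) in CH2Cl2 at 0 °C. The parent ketene reacts with ynol ethers but hardly with styrene-type alkenes and introduces no metal salt, so 15 should form directly and step 8 is not needed. This fallback makes no compound outside the list and is entered as F0.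

Step 12. Ionisation of the trioxygenated benzylic position under the acidic fluoride (dehydration towards a stilbene), or partial loss of the aryl silyl group, may occur. The fallback sets out from 24 and comes back at 27, with the order of events changed. n-Bu4NF in THF at 0 °C removes both silyl groups under basic conditions to give 2-{1-hydroxy-2-[8-(methoxymethoxy)-2,2-dimethyl-2H-chromen-6-yl]ethyl}-3-methoxy-5-(methoxymethoxy)phenol F8. Oxidation of the benzylic alcohol of F8 with MnO2 in CH2Cl2, which tolerates the free phenol, gives 27 and bypasses steps 13 and 14.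

## Further compounds

F1 | step 10 | 3-(methoxymethoxy)cyclobut-2-en-1-one | COCOC1=CC(=O)C1
F2 | step 10 | 3-methoxy-5-(methoxymethoxy)-2-{2-[8-(methoxymethoxy)-2,2-dimethyl-2H-chromen-6-yl]-1-(triethylsilyloxy)ethyl}phenol (racemic) | COc1cc(OCOC)cc(O)c1C(Cc1cc(OCOC)c2OC(C)(C)C=Cc2c1)O[Si](CC)(CC)CC
F3 | step 9 | ethynyltrimethylsilane | C#C[Si](C)(C)C
F4 | step 9 | trimethyl{[tri(propan-2-yl)silyloxy]ethynyl}silane | C[Si](C)(C)C#CO[Si](C(C)C)(C(C)C)C(C)C
F5 | step 6 | 3-methoxycyclobut-2-en-1-one | COC1=CC(=O)C1
F6 | step 6 | 2-iodo-3-methoxycyclobut-2-en-1-one | COC1=C(I)C(=O)C1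
F7 | step 6 | 2-{1-hydroxy-2-[8-(methoxymethoxy)-2,2-dimethyl-2H-chromen-6-yl]ethyl}-3-methoxycyclobut-2-en-1-one (racemic) | COC1=C(C(O)Cc2cc(OCOC)c3OC(C)(C)C=Cc3c2)C(=O)C1
F0 | step 7 | none | none
F8 | step 12 | 2-{1-hydroxy-2-[8-(methoxymethoxy)-2,2-dimethyl-2H-chromen-6-yl]ethyl}-3-methoxy-5-(methoxymethoxy)phenol (racemic) | COc1cc(OCOC)cc(O)c1C(O)Cc1cc(OCOC)c2OC(C)(C)C=Cc2c1
A1 | alternative 1 | 7-hydroxy-5-methoxy-3-[8-(methoxymethoxy)-2,2-dimethyl-2H-chromen-6-yl]-4H-chromen-4-one | COc1cc(O)cc2occ(-c3cc(OCOC)c4c(c3)C=CC(C)(C)O4)c(=O)c12
A2 | alternative 1 | 3-[8-(methoxymethoxy)-2,2-dimethyl-2H-chromen-6-yl]-5-(phenylsulfinyl)-4H-pyran-4-one (racemic at sulfur) | O=c1c(S(=O)c2ccccc2)cocc1-c1cc(OCOC)c2OC(C)(C)C=Cc2c1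
A3 | alternative 1 | 1,1-dimethoxy-3-(trimethylsilyloxy)buta-1,3-diene | COC(OC)=CC(=C)O[Si](C)(C)C
A4 | alternative 2 | 8-(methoxymethoxy)-2,2-dimethyl-2H-chromene-6-carbaldehyde | O=Cc1cc(OCOC)c2OC(C)(C)C=Cc2c1
A5 | alternative 2 | 3-ethenyl-5-(methoxymethoxy)-4-[(2-methylbut-3-en-2-yl)oxy]benzaldehyde | O=Cc1cc(OCOC)c(OC(C)(C)C=C)c(C=C)c1
A6 | alternative 3 | 5-methoxy-7-(methoxymethoxy)-3-[8-(methoxymethoxy)-2,2-dimethyl-2H-chromen-6-yl]-4H-chromen-4-one | COc1cc(OCOC)cc2occ(-c3cc(OCOC)c4c(c3)C=CC(C)(C)O4)c(=O)c12
A7 | alternative 3 | 3-methoxy-5-(methoxymethoxy)-2-(trimethylsilyl)phenyl trifluoromethanesulfonate | COCOc1cc(OC)c([Si](C)(C)C)c(OS(=O)(=O)C(F)(F)F)c1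
A8 | alternative 3 | methyl 3-hydroxy-2-[8-(methoxymethoxy)-2,2-dimethyl-2H-chromen-6-yl]prop-2-enoate | COC(=O)C(=CO)c1cc(OCOC)c2OC(C)(C)C=Cc2c1
A9 | alternative 3 | 3-methoxy-5-(methoxymethoxy)benzyne | COCOC1=CC#CC(OC)=C1
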